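The cyclopentane end group is made by a (3+2) annulation that forms, in one operation, the ring CH2–CH2 bond and the bond joining the chain-bearing ring CH to the C(CH3)(OH) carbon. The key step exploits the cis relation between that chain-bearing CH and the neighbouring CH(CMe2OH) of the five-membered ring: both sit in a cis-fused γ-lactone, which is used as its methylene enol ether fused to a cyclopropane, a bicyclic vinylcyclopropane made from a meso cyclopropane diester. Thiyl-radical catalysis opens the cyclopropane CH2 bond and inserts isopropenyl boronate; the C–B bond then becomes the tertiary hydroxyl. A lactol Wittig reaction with a C30 polyenyl phosphonium salt completes the carotenoid.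

Key step: step 4

Remark on numbering: carotenoid end-group locants are used in the explanations: C-1 = CMe2(OH) carbon, C-2 = ring CH bearing it, C-3 and C-4 = ring CH2 groups, C-5 = ring C(CH3)(OH), C-6 = ring CH bearing the chain, C-7/C-8 = first chain alkene.
Remark on geometry: Z isomers formed in the two Wittig steps are taken to equilibrate thermally to the all-E polyene, as is usual for unhindered carotenoid double bonds.

Step 1
Reactants: 1 dimethyl cis-cyclopropane-1,2-dicarboxylate (meso)
Product: 2 (1S,2R)-2-(methoxycarbonyl)cyclopropane-1-carboxylic acid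
Conditions: pig liver esterase, NaH2PO4/Na2HPO4 buffer pH 7, 25 °C, pH-stat with 1 M NaOH (1 equiv); then HCl to pH 2, EtOAc extraction
Reagents that add atoms: water, O
Why: Enzymatic desymmetrisation (enantiotopic-group-selective ester hydrolysis) of the meso diester, in which the esterase is expected to hydrolyse the pro-S ester group and so fix both cyclopropane stereocentres as 1S,2R.

Step 2
Reactants: 2 (1S,2R)-2-(methoxycarbonyl)cyclopropane-1-carboxylic acid
Product: 4 (1S,5R)-4,4-dimethyl-3-oxabicyclo[3.1.0]hexan-2-one, via hydroxy acid 3 (not isolated)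
Conditions: MeMgBr (3.5 equiv), THF, 0 °C to 25 °C; then aqueous citric acid (pH 4), 25 °C
Reagents that add atoms: methylmagnesium bromide, C[Mg]Br
Why: Grignard double addition to the ester while the acid is masked as its unreactive magnesium carboxylate, followed by spontaneous lactonisation of the cis tertiary hydroxy acid; no stereocentre is touched and the mild acid avoids ionising the cyclopropylcarbinyl C–O bond.

Step 3
Reactants: 4 (1S,5R)-4,4-dimethyl-3-oxabicyclo[3.1.0]hexan-2-one
Product: 5 (1S,5R)-4,4-dimethyl-2-methylidene-3-oxabicyclo[3.1.0]hexane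
Conditions: Cp2TiMe2 (2.2 equiv), toluene, 65 °C, dark; filtration through basic Al2O3; used as a solution
Reagents that add atoms: dimethyltitanocene (Cp2TiMe2), C[Ti](C)(C1C=CC=C1)C1C=CC=C1
Why: Petasis methylenation of the lactone carbonyl (Cp2Ti=CH2, oxatitanacyclobutane, loss of titanocene oxide) under neutral conditions gives the exocyclic enol ether, a vinylcyclopropane locked in a bicycle, with both stereocentres untouched.

Step 4
Reactants: 5 (1S,5R)-4,4-dimethyl-2-methylidene-3-oxabicyclo[3.1.0]hexane; 6 4,4,5,5-tetramethyl-2-(prop-1-en-2-yl)-1,3,2-dioxaborolane (isopropenylboronic acid pinacol ester)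
Product: 7 (3aR,6S,6aR)-3,3,6-trimethyl-1-methylidene-6-(4,4,5,5-tetramethyl-1,3,2-dioxaborolan-2-yl)hexahydro-1H-cyclopenta[c]furan
Conditions: PhSSPh (0.2 equiv), AIBN (0.1 equiv), 6 (5 equiv), degassed benzene at high concentration, sunlamp irradiation, 40 °C
Reagents that add atoms: none
Why: PhS• adds reversibly to the exocyclic CH2 of 5; the tertiary α-oxy cyclopropylcarbinyl radical at C-7 opens to the primary C-3 radical, which adds to the CH2 terminus of 6 (new C-3–C-4 bond), and the resulting tertiary α-boryl C-5 radical closes onto the enol-ether carbon C-6 (new C-5–C-6 bond) before β-scission of the C–S bond returns PhS• and the exocyclic enol ether. The closest known reaction type is the thiyl-radical-catalysed (3+2) annulation of vinylcyclopropanes with alkenes. The cyclopentane is closed in the 5-exo-trig mode onto the endocyclic enol ether. C-6 is set by the obligatory cis fusion of the two five-membered rings, hence by the untouched C-2 stereocentre from the cyclopropane, and the quaternary C-5 is set in the same closure with the bulky pinacolboryl group on the convex (exo) face and CH3 on the concave face next to C-7. The step needs cleavage of the external C-6–C-3 cyclopropane bond and not of the ring-fusion bond, which the bicycle secures because only the external bond overlaps with the radical p orbital and excess 6 traps the primary radical quickly; it also needs head-to-tail addition to 6, secured by attack at the unsubstituted terminus to give the boron-stabilised radical.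

Step 5
Reactants: 7 (3aR,6S,6aR)-3,3,6-trimethyl-1-methylidene-6-(4,4,5,5-tetramethyl-1,3,2-dioxaborolan-2-yl)hexahydro-1H-cyclopenta[c]furan
Product: 8 (3aR,6S,6aR)-3,3,6-trimethyl-6-(4,4,5,5-tetramethyl-1,3,2-dioxaborolan-2-yl)hexahydro-1H-cyclopenta[c]furan-1-one
Conditions: O3, CH2Cl2, −78 °C (to first blue colour); then Me2S, −78 °C to 25 °C
Reagents that add atoms: ozone, [O-][O+]=O
Why: Ozonolysis of the electron-rich exocyclic enol ether cleaves only its C=C bond and returns the γ-lactone carbonyl (the CH2 leaves as formaldehyde), while the alkyl boronate and the three stereocentres are inert.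

Step 6
Reactants: 8 (3aR,6S,6aR)-3,3,6-trimethyl-6-(4,4,5,5-tetramethyl-1,3,2-dioxaborolan-2-yl)hexahydro-1H-cyclopenta[c]furan-1-one
Product: 9 (3aR,6R,6aR)-6-hydroxy-3,3,6-trimethylhexahydro-1H-cyclopenta[c]furan-1-one
Conditions: NaBO3·4H2O (5 equiv), THF/H2O (1:1), 25 °C; then aqueous citric acid to pH 4 (re-closes any opened lactone)
Reagents that add atoms: sodium perborate (NaBO3), [Na+].[O-]OB=O
Why: Oxidation of the tertiary C–B bond through a boron ate complex and 1,2-shift of carbon from boron to oxygen, which proceeds with retention, so the boron-bearing quaternary centre becomes the tertiary alcohol with unchanged spatial arrangement (the descriptor changes from S to R only by priority).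

Step 7
Reactants: 9 (3aR,6R,6aR)-6-hydroxy-3,3,6-trimethylhexahydro-1H-cyclopenta[c]furan-1-one
Product: 10 (3aR,6R,6aR)-3,3,6-trimethylhexahydro-1H-cyclopenta[c]furan-1,6-diol (lactol, mixture of anomers)
Conditions: i-Bu2AlH (DIBAL-H, 2.3 equiv), CH2Cl2, −78 °C; aqueous KNaC4H4O6 (potassium sodium tartrate) work-up
Reagents that add atoms: none
Why: Partial reduction of the lactone, whose tetrahedral aluminium hemiacetal is stable at −78 °C and gives the lactol on work-up (one equivalent of hydride is consumed by the free hydroxyl); the ring stereocentres are untouched and the anomeric mixture is inconsequential.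

Step 8
Reactants: 11 geranyl bromide, (2E)-1-bromo-3,7-dimethylocta-2,6-diene
Product: 12 [(2E)-3,7-dimethylocta-2,6-dien-1-yl]triphenylphosphonium bromide
Conditions: PPh3 (1.05 equiv), toluene, 25 °C, dark
Reagents that add atoms: triphenylphosphine, c1ccc(cc1)P(c1ccccc1)c1ccccc1
Why: SN2 quaternisation of phosphorus at the primary allylic carbon, with retention of the E trisubstituted alkene.

Step 9
Reactants: 12 [(2E)-3,7-dimethylocta-2,6-dien-1-yl]triphenylphosphonium bromide; 13 crocetin dialdehyde, (2E,4E,6E,8E,10E,12E,14E)-2,6,11,15-tetramethylhexadeca-2,4,6,8,10,12,14-heptaenedial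
Product: 15 all-E 8'-apo-ψ-caroten-8'-al (apo-8'-lycopenal), via geranylidene ylide 14 (not isolated)
Conditions: 13 (3 equiv), NaOMe (1.1 equiv), CH2Cl2/MeOH, 0 °C to 25 °C, dark, slow addition of 12; then heptane, reflux (Z to E equilibration); excess 13 recovered
Reagents that add atoms: none
Why: Wittig olefination of one formyl group of the symmetrical dialdehyde, with mono-olefination favoured by the excess of dialdehyde and slow ylide generation; the new disubstituted alkene forms as a Z/E mixture that is equilibrated thermally to the all-E polyene.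

Step 10
Reactants: 15 all-E 8'-apo-ψ-caroten-8'-al
Product: 16 all-E 8'-apo-ψ-caroten-8'-ol
Conditions: NaBH4, THF/EtOH, 0 °C, dark
Reagents that add atoms: none
Why: Chemoselective 1,2-reduction of the conjugated polyenal by borohydride to the primary allylic alcohol.

Step 11
Reactants: 16 all-E 8'-apo-ψ-caroten-8'-ol
Product: 17 [(2E,4E,6E,8E,10E,12E,14E,16E,18E)-2,6,11,15,19,23-hexamethyltetracosa-2,4,6,8,10,12,14,16,18,22-decaen-1-yl]triphenylphosphonium bromide
Conditions: PPh3·HBr (1.1 equiv), CH2Cl2/MeOH, 25 °C, dark, argon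
Reagents that add atoms: triphenylphosphine hydrobromide, Br.c1ccc(cc1)P(c1ccccc1)c1ccccc1
Why: Acid-promoted ionisation of the allylic alcohol to the delocalised polyenyl cation and capture by PPh3 at the unhindered terminal carbon (SN1-type phosphonium salt formation, standard for retinyl and apo-carotenyl alcohols), which keeps the fully conjugated all-E chain.

Step 12
Reactants: 10 (3aR,6R,6aR)-3,3,6-trimethylhexahydro-1H-cyclopenta[c]furan-1,6-diol; 17 the C30 phosphonium bromide
Product: 20 (all-E,2R,5R,6R)-2,6-cyclolycopene-1,5-diol, via C30 ylide 18 (not isolated), via hydroxy aldehyde 19 (not isolated)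
Conditions: 17 (1.3 equiv), 1,2-epoxybutane/EtOH (1:1), 60 °C, dark, argon; then heptane/EtOH, reflux (7Z to 7E equilibration), crystallisation
Reagents that add atoms: none
Why: Wittig olefination of the lactol through its open hydroxy aldehyde tautomer, with the ylide generated in low stationary concentration (bromide opens the epoxide to an alkoxide base) so that the formyl-bearing stereocentre and the β-hydroxy aldehyde survive; the olefination forms the C-7/C-8 alkene, creates no stereocentre and unmasks the CMe2OH group.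

Compound list
1 | dimethyl cis-cyclopropane-1,2-dicarboxylate (meso) | COC(=O)[C@H]1C[C@H]1C(=O)OC | starting material
2 | (1S,2R)-2-(methoxycarbonyl)cyclopropane-1-carboxylic acid | OC(=O)[C@H]1C[C@H]1C(=O)OC | intermediate
3 | (1S,2R)-2-(2-hydroxypropan-2-yl)cyclopropane-1-carboxylic acid | OC(=O)[C@H]1C[C@H]1C(C)(C)O | intermediate (not isolated)
4 | (1S,5R)-4,4-dimethyl-3-oxabicyclo[3.1.0]hexan-2-one | CC1(C)OC(=O)[C@H]2C[C@@H]12 | intermediate
5 | (1S,5R)-4,4-dimethyl-2-methylidene-3-oxabicyclo[3.1.0]hexane | CC1(C)OC(=C)[C@H]2C[C@@H]12 | intermediate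
6 | 4,4,5,5-tetramethyl-2-(prop-1-en-2-yl)-1,3,2-dioxaborolane | CC(=C)B1OC(C)(C)C(C)(C)O1 | starting material
7 | (3aR,6S,6aR)-3,3,6-trimethyl-1-methylidene-6-(4,4,5,5-tetramethyl-1,3,2-dioxaborolan-2-yl)hexahydro-1H-cyclopenta[c]furan | C=C1OC(C)(C)[C@@H]2CC[C@@](C)(B3OC(C)(C)C(C)(C)O3)[C@H]12 | intermediate
8 | (3aR,6S,6aR)-3,3,6-trimethyl-6-(4,4,5,5-tetramethyl-1,3,2-dioxaborolan-2-yl)hexahydro-1H-cyclopenta[c]furan-1-one | O=C1OC(C)(C)[C@@H]2CC[C@@](C)(B3OC(C)(C)C(C)(C)O3)[C@H]12 | intermediate
9 | (3aR,6R,6aR)-6-hydroxy-3,3,6-trimethylhexahydro-1H-cyclopenta[c]furan-1-one | O=C1OC(C)(C)[C@@H]2CC[C@@](C)(O)[C@H]12 | intermediate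
10 | (3aR,6R,6aR)-3,3,6-trimethylhexahydro-1H-cyclopenta[c]furan-1,6-diol (anomeric mixture) | OC1OC(C)(C)[C@@H]2CC[C@@](C)(O)[C@H]12 | intermediate
11 | geranyl bromide | CC(C)=CCC/C(C)=C/CBr | starting material
12 | [(2E)-3,7-dimethylocta-2,6-dien-1-yl]triphenylphosphonium bromide | CC(C)=CCC/C(C)=C/C[P+](c1ccccc1)(c1ccccc1)c1ccccc1.[Br-] | intermediate
13 | crocetin dialdehyde | O=C/C(C)=C/C=C/C(C)=C/C=C/C=C(C)/C=C/C=C(C)/C=O | starting material
14 | [(2E)-3,7-dimethylocta-2,6-dien-1-ylidene]triphenylphosphorane | CC(C)=CCC/C(C)=C/C=P(c1ccccc1)(c1ccccc1)c1ccccc1 | intermediate (not isolated)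
15 | all-E 8'-apo-ψ-caroten-8'-al | CC(C)=CCC/C(C)=C/C=C/C(C)=C/C=C/C(C)=C/C=C/C=C(C)/C=C/C=C(C)/C=O | intermediate
16 | all-E 8'-apo-ψ-caroten-8'-ol | CC(C)=CCC/C(C)=C/C=C/C(C)=C/C=C/C(C)=C/C=C/C=C(C)/C=C/C=C(C)/CO | intermediate
17 | [(2E,4E,6E,8E,10E,12E,14E,16E,18E)-2,6,11,15,19,23-hexamethyltetracosa-2,4,6,8,10,12,14,16,18,22-decaen-1-yl]triphenylphosphonium bromide | CC(C)=CCC/C(C)=C/C=C/C(C)=C/C=C/C(C)=C/C=C/C=C(C)/C=C/C=C(C)/C[P+](c1ccccc1)(c1ccccc1)c1ccccc1.[Br-] | intermediate
18 | the ylide of 17, (hexamethyltetracosadecaenylidene)triphenylphosphorane | CC(C)=CCC/C(C)=C/C=C/C(C)=C/C=C/C(C)=C/C=C/C=C(C)/C=C/C=C(C)/C=P(c1ccccc1)(c1ccccc1)c1ccccc1 | intermediate (not isolated)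
19 | (1R,2R,5R)-2-hydroxy-5-(2-hydroxypropan-2-yl)-2-methylcyclopentane-1-carbaldehyde | O=C[C@@H]1[C@H](C(C)(C)O)CC[C@@]1(C)O | intermediate (not isolated)
20 | (all-E,2R,5R,6R)-2,6-cyclolycopene-1,5-diol | CC(C)=CCC/C(C)=C/C=C/C(C)=C/C=C/C(C)=C/C=C/C=C(C)/C=C/C=C(C)/C=C/[C@@H]1[C@H](C(C)(C)O)CC[C@@]1(C)O | target

Total step count: 12. Longest linear sequence: 8 steps (steps 1 to 7, then step 12); the polyene arm (steps 8 to 11, then step 12) is 5 steps.

Steps most likely to fail

1. Step 4 (key step). The ring-opened primary radical can re-close and leak through the slower cleavage of the ring-fusion bond (ring expansion to a six-membered radical) if intermolecular capture by the vinylboronate is too slow, and the 5-exo closure may discriminate poorly between the two faces at the boron-bearing carbon. The fallback sets out from 5 and comes back to the route at 9; it changes the two-carbon partner and the way the tertiary C–O bond is made. The same thiyl-catalysed annulation is run with 3-methylbut-3-en-2-one (CC(=C)C(C)=O), a much faster acceptor for the nucleophilic primary radical whose adduct radical is polarity-matched to the enol ether, to give 1-[(3aR,6R,6aR)-3,3,6-trimethyl-1-methylidenehexahydro-1H-cyclopenta[c]furan-6-yl]ethan-1-one F1. Ozonolysis (O3, CH2Cl2, −78 °C; Me2S) gives (3aR,6R,6aR)-6-acetyl-3,3,6-trimethylhexahydro-1H-cyclopenta[c]furan-1-one F2. Baeyer–Villiger oxidation (CF3CO3H, Na2HPO4, CH2Cl2, 0 °C) migrates the quaternary ring carbon with retention to give (3aR,6R,6aR)-3,3,6-trimethyl-1-oxohexahydro-1H-cyclopenta[c]furan-6-yl acetate F3. Methanolysis (K2CO3, MeOH, 25 °C; then citric acid) gives 9.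

2. Step 12. In the open hydroxy aldehyde the formyl-bearing ring carbon can epimerise under base, the tertiary β-hydroxyl can trigger retro-aldol cleavage or β-elimination, and the Z to E equilibration may stay incomplete. The fallback sets out from 9 and comes back at 20; it adds a protecting group and uses a preformed ylide at low temperature. Silylation (Et3SiOSO2CF3, 2,6-lutidine, CH2Cl2, 0 °C) gives (3aR,6R,6aR)-3,3,6-trimethyl-6-[(triethylsilyl)oxy]hexahydro-1H-cyclopenta[c]furan-1-one F4. Reduction with i-Bu2AlH at −78 °C gives (3aR,6R,6aR)-3,3,6-trimethyl-6-[(triethylsilyl)oxy]hexahydro-1H-cyclopenta[c]furan-1-ol F5. Olefination with ylide 18 preformed from 17 and NaN(SiMe3)2 (THF, −78 °C to 0 °C), then thermal equilibration, gives (all-E,2R,5R,6R)-5-[(triethylsilyl)oxy]-2,6-cyclolycopen-1-ol F6. Desilylation (Bu4NF, THF, 0 °C) gives 20.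

3. Step 1. The enzyme preparation may discriminate the two enantiotopic ester groups insufficiently, or select them in the opposite sense, and the low enantiomeric purity would be carried through the route. The fallback sets out from 1 and comes back at 2; it replaces the enzymatic hydrolysis by an alkaloid-mediated anhydride opening. Saponification (NaOH, H2O; then HCl) gives cis-cyclopropane-1,2-dicarboxylic acid F7. Dehydration (Ac2O, reflux) gives the meso anhydride 3-oxabicyclo[3.1.0]hexane-2,4-dione F8. Methanolysis mediated by a stoichiometric cinchona alkaloid (quinine or quinidine, which give opposite half-esters; MeOH, toluene, −55 °C) then gives 2 with the alkaloid that delivers the (1S,2R) half-ester.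

Further compounds
F1 | step 4 | 1-[(3aR,6R,6aR)-3,3,6-trimethyl-1-methylidenehexahydro-1H-cyclopenta[c]furan-6-yl]ethan-1-one | C=C1OC(C)(C)[C@@H]2CC[C@@](C)(C(C)=O)[C@H]12
F2 | step 4 | (3aR,6R,6aR)-6-acetyl-3,3,6-trimethylhexahydro-1H-cyclopenta[c]furan-1-one | O=C1OC(C)(C)[C@@H]2CC[C@@](C)(C(C)=O)[C@H]12
F3 | step 4 | (3aR,6R,6aR)-3,3,6-trimethyl-1-oxohexahydro-1H-cyclopenta[c]furan-6-yl acetate | O=C1OC(C)(C)[C@@H]2CC[C@@](C)(OC(C)=O)[C@H]12
F4 | step 12 | (3aR,6R,6aR)-3,3,6-trimethyl-6-[(triethylsilyl)oxy]hexahydro-1H-cyclopenta[c]furan-1-one | O=C1OC(C)(C)[C@@H]2CC[C@@](C)(O[Si](CC)(CC)CC)[C@H]12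
F5 | step 12 | (3aR,6R,6aR)-3,3,6-trimethyl-6-[(triethylsilyl)oxy]hexahydro-1H-cyclopenta[c]furan-1-ol | OC1OC(C)(C)[C@@H]2CC[C@@](C)(O[Si](CC)(CC)CC)[C@H]12
F6 | step 12 | (all-E,2R,5R,6R)-5-[(triethylsilyl)oxy]-2,6-cyclolycopen-1-ol | CC(C)=CCC/C(C)=C/C=C/C(C)=C/C=C/C(C)=C/C=C/C=C(C)/C=C/C=C(C)/C=C/[C@@H]1[C@H](C(C)(C)O)CC[C@@]1(C)O[Si](CC)(CC)CC
F7 | step 1 | cis-cyclopropane-1,2-dicarboxylic acid | OC(=O)[C@H]1C[C@H]1C(O)=O
F8 | step 1 | 3-oxabicyclo[3.1.0]hexane-2,4-dione (meso anhydride) | O=C1OC(=O)[C@H]2C[C@@H]12
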